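**Retrosynthetic overview**

1. The route rests on the all-cis tetrahydrofuran: O1, C2 bearing ring B, C3 bearing CH2OH, C4 bearing the ring A benzyl group, C5. If the C3 side-chain carbon (as C=O) is joined through oxygen to the benzylic carbon on C4, this ring becomes a cis-fused 3,7-dioxabicyclo[3.3.0]octan-2-one with ring B endo. Hydrogenolysis, acid reduction and desilylation take that bicycle back to the target.
2. The bicycle is made from an α-diazo-γ-butyrolactone by rhodium carbenoid 1,5 C–H insertion into the benzylic ether CH2. This forms the C2–C3 bond and closes the tetrahydrofuran.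
3. The diazolactone is cut at the ether oxygen into a trans hydroxymethyl lactone (Evans syn-aldol of a succinate imide with O-benzylvanillin, then lactonisation) and the benzylic trichloroacetimidate of the bis(dihydrobenzofuran).
4. The bis(dihydrobenzofuran) is grown from 5-iodovanillin (used twice) and 4-benzyloxy-3-methoxybenzyl alcohol by two rounds of aryl diazoacetate formation and enantioselective carbenoid C–H insertion, one catalyst enantiomer per unit.
5. Ring order: dihydrofuran on ring C (unit C), dihydrofuran on ring B (unit B), γ-lactone, tetrahydrofuran. Ring A is the guaiacyl ring of the C4 benzyl group, rings B and C are the benzo rings of the two dihydrobenzofurans (B sits on C2), ring D is the terminal guaiacyl ring.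

Key step: step 19

Assumption: Rh2(R-PTTL)4 is taken to give the (2S)-dihydrobenzofuran and Rh2(S-PTTL)4 the (2R) one, by analogy with simpler aryl diazoacetates; if the sense is reversed for these substrates, the two catalysts change places between steps 3 and 7.

**Route**

Step 1
Reactants: 1 5-iodovanillin (4-hydroxy-3-iodo-5-methoxybenzaldehyde); 2 4-benzyloxy-3-methoxybenzyl alcohol
Product: 3 4-[(4-benzyloxy-3-methoxybenzyl)oxy]-3-iodo-5-methoxybenzaldehyde
Conditions: PPh3, DIAD, THF, 0 °C → rt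
Reagents that add atoms: none
Why: Mitsunobu etherification of an acidic phenol (formyl and iodo groups lower its pKa) with a primary benzylic alcohol should give the aryl benzyl ether without a benzylic halide; no stereocentre is involved.

Step 2
Reactants: 3 4-[(4-benzyloxy-3-methoxybenzyl)oxy]-3-iodo-5-methoxybenzaldehyde
Product: 4 ethyl 2-{2-[(4-benzyloxy-3-methoxybenzyl)oxy]-5-formyl-3-methoxyphenyl}-2-diazoacetate
Conditions: ethyl diazoacetate, Pd(PPh3)4 (5 mol%), Ag2CO3 (0.5 equiv), Et3N, toluene, rt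
Reagents that add atoms: ethyl diazoacetate, CCOC(=O)C=[N+]=[N-]
Why: Palladium-catalysed cross-coupling of an aryl iodide with the C–H bond of a diazoacetate (oxidative addition, palladation of the diazo carbon, reductive elimination) should give the aryl diazoacetate with the diazo group intact, Ag2CO3 taking up the iodide.

Step 3
Reactants: 4 ethyl 2-{2-[(4-benzyloxy-3-methoxybenzyl)oxy]-5-formyl-3-methoxyphenyl}-2-diazoacetate
Product: 6 ethyl (2S,3S)-2-(4-benzyloxy-3-methoxyphenyl)-5-formyl-7-methoxy-2,3-dihydrobenzofuran-3-carboxylate (trans ester of unit C), via cis-(2S,3R) ester 5 (not isolated)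
Conditions: Rh2(R-PTTL)4 (dirhodium tetrakis[N-phthaloyl-(R)-tert-leucinate], 1 mol%), toluene, −60 °C; then NaOEt (0.3 equiv), EtOH, 0 °C → rt
Reagents that add atoms: none
Why: Enantioselective intramolecular 1,5 C–H insertion of the aryl ester rhodium carbenoid into the benzylic ether C–H bond should close the dihydrofuran as the cis ester with C2 fixed by the chiral carboxylate ligands, and catalytic ethoxide then epimerises only the α-aryl ester carbon C3 to the more stable 2,3-trans isomer.

Step 4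
Reactants: 6 trans ester aldehyde of unit C
Product: 7 ethyl (2S,3S)-2-(4-benzyloxy-3-methoxyphenyl)-5-(hydroxymethyl)-7-methoxy-2,3-dihydrobenzofuran-3-carboxylate
Conditions: NaBH4, EtOH/THF, 0 °C
Reagents that add atoms: none
Why: Chemoselective borohydride reduction should convert the aryl aldehyde into the benzylic alcohol while the ethyl ester and both stereocentres stay untouched at 0 °C.

Step 5
Reactants: 7 ethyl (2S,3S)-2-(4-benzyloxy-3-methoxyphenyl)-5-(hydroxymethyl)-7-methoxy-2,3-dihydrobenzofuran-3-carboxylate; 1 5-iodovanillin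
Product: 8 ethyl (2S,3S)-2-(4-benzyloxy-3-methoxyphenyl)-5-[(4-formyl-2-iodo-6-methoxyphenoxy)methyl]-7-methoxy-2,3-dihydrobenzofuran-3-carboxylate
Conditions: PPh3, DIAD, THF, 0 °C → rt
Reagents that add atoms: none
Why: A second Mitsunobu etherification, of the ring C benzylic alcohol with the acidic phenol of 5-iodovanillin, should bring in ring B and create the next benzylic ether CH2 under neutral conditions that leave the ester-bearing stereocentres alone.

Step 6
Reactants: 8 iodo aryl ether of unit C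
Product: 9 ethyl (2S,3S)-2-(4-benzyloxy-3-methoxyphenyl)-5-{[2-(1-diazo-2-ethoxy-2-oxoethyl)-4-formyl-6-methoxyphenoxy]methyl}-7-methoxy-2,3-dihydrobenzofuran-3-carboxylate
Conditions: ethyl diazoacetate, Pd(PPh3)4 (5 mol%), Ag2CO3 (0.5 equiv), Et3N, toluene, rt
Reagents that add atoms: ethyl diazoacetate, CCOC(=O)C=[N+]=[N-]
Why: The same palladium-catalysed aryl iodide–diazoacetate cross-coupling as in step 2 should work here, since the ester and aldehyde are spectators and Et3N is too weak a base to touch the α-aryl ester.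

Step 7
Reactants: 9 aryl diazoacetate carrying unit C
Product: 11 ethyl (2R,3R)-2-[(2S,3S)-2-(4-benzyloxy-3-methoxyphenyl)-3-(ethoxycarbonyl)-7-methoxy-2,3-dihydrobenzofuran-5-yl]-5-formyl-7-methoxy-2,3-dihydrobenzofuran-3-carboxylate (trans in both units), via cis-(2R,3S) unit B diester 10 (not isolated)
Conditions: Rh2(S-PTTL)4 (dirhodium tetrakis[N-phthaloyl-(S)-tert-leucinate], 1 mol%), toluene, −60 °C; then NaOEt (0.3 equiv), EtOH, 0 °C → rt
Reagents that add atoms: none
Why: The same carbenoid 1,5 C–H insertion and epimerisation pair as in step 3, now with the enantiomeric catalyst, should set C2 of the new dihydrofuran on ring B as R under catalyst control (the unit C stereocentres are remote and already trans), after which ethoxide moves only the new C3 to trans.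

Step 8
Reactants: 11 trans,trans diester aldehyde
Product: 12 bis(dihydrobenzofuran) triol: unit B (2R,3S) with 3-CH2OH and 5-CH2OH, unit C (2S,3R) with 3-CH2OH and 2-(4-benzyloxy-3-methoxyphenyl)
Conditions: LiAlH4, THF, 0 °C
Reagents that add atoms: none
Why: Hydride reduction with LiAlH4 should take the aldehyde and both ethyl esters to primary alcohols in one operation, hydride addition being faster than enolisation, so the trans stereocentres are kept.

Step 9
Reactants: 12 bis(dihydrobenzofuran) triol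
Product: 13 (2R,3S)-2-[(2S,3R)-2-(4-benzyloxy-3-methoxyphenyl)-3-(hydroxymethyl)-7-methoxy-2,3-dihydrobenzofuran-5-yl]-3-(hydroxymethyl)-7-methoxy-2,3-dihydrobenzofuran-5-carbaldehyde
Conditions: MnO2 (activated, excess), CH2Cl2, rt
Reagents that add atoms: none
Why: Selective benzylic oxidation with MnO2 should convert only the ring B benzylic alcohol into the aldehyde and leave the two aliphatic primary alcohols, which differentiates the three hydroxyl groups.

Step 10
Reactants: 13 aldehyde diol
Product: 14 bis(tert-butyldimethylsilyl) ether of 13 (both 3-CH2OTBS, 5-CHO on ring B)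
Conditions: TBSCl, imidazole, DMF, rt
Reagents that add atoms: tert-butyldimethylsilyl chloride, CC(C)(C)[Si](C)(C)Cl
Why: Standard silylation of primary alcohols should give TBS ethers that withstand the later base, carbenoid, hydrogenolysis and borane steps.

Step 11
Reactants: 14 bis-TBS aldehyde
Product: 15 bis-TBS benzylic alcohol (5-CH2OH on ring B)
Conditions: NaBH4, MeOH/THF, 0 °C
Reagents that add atoms: none
Why: Borohydride reduction of the aryl aldehyde should give the benzylic alcohol with silyl ethers and stereocentres unchanged.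

Step 12
Reactants: 15 bis-TBS benzylic alcohol
Product: 16 ring B benzylic 2,2,2-trichloroacetimidate of 15
Conditions: Cl3CCN, DBU (cat.), CH2Cl2, 0 °C; used crude
Reagents that add atoms: trichloroacetonitrile, N#CC(Cl)(Cl)Cl
Why: Base-catalysed addition of the alcohol to trichloroacetonitrile (imidate formation) should give the benzylic trichloroacetimidate, which is taken on without chromatography because an electron-rich benzylic imidate is sensitive to acid and silica.

Step 13
Reactants: 17 (S)-4-benzyloxazolidin-2-one; 18 methyl 4-chloro-4-oxobutanoate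
Product: 19 methyl 4-[(S)-4-benzyl-2-oxooxazolidin-3-yl]-4-oxobutanoate
Conditions: n-BuLi, THF, −78 °C; then 18, −78 → 0 °C
Reagents that add atoms: none
Why: N-Acylation of the lithiated oxazolidinone with the succinic half-ester acid chloride should give the succinate imide cleanly.

Step 14
Reactants: 19 succinate imide; 20 4-benzyloxy-3-methoxybenzaldehyde (O-benzylvanillin)
Product: 22 (S)-4-benzyl-3-{[(2S,3S)-2-(4-benzyloxy-3-methoxyphenyl)-5-oxotetrahydrofuran-3-yl]carbonyl}oxazolidin-2-one (trans lactone), via syn-aldol hydroxy ester 21 (not isolated)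
Conditions: Bu2BOTf, iPr2NEt, CH2Cl2, 0 °C; 20, −78 → 0 °C; pH 7 buffer, MeOH, H2O2; then TsOH·H2O (cat.), CH2Cl2, rt
Reagents that add atoms: none
Why: In this Evans syn-aldol reaction the (Z)-dibutylboron enolate forms only at the imide α-carbon and adds to the aldehyde through a Zimmerman–Traxler chair on the face away from the auxiliary benzyl group, which sets both stereocentres (3S,4S); the hydroxy ester then lactonises under acid catalysis to the trans γ-lactone.

Step 15
Reactants: 22 lactone imide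
Product: 23 (2S,3S)-2-(4-benzyloxy-3-methoxyphenyl)-5-oxotetrahydrofuran-3-carboxylic acid
Conditions: LiOH, H2O2, THF/H2O, 0 °C; Na2SO3; then 1 M HCl to pH 2
Reagents that add atoms: hydrogen peroxide, OO
Why: Lithium hydroperoxide should cleave the exocyclic imide carbonyl selectively (auxiliary hydrolysis), any opened lactone re-closes on acidification, and the stereocentres are not epimerised at 0 °C.

Step 16
Reactants: 23 lactone acid
Product: 24 (4R,5S)-5-(4-benzyloxy-3-methoxyphenyl)-4-(hydroxymethyl)dihydrofuran-2(3H)-one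
Conditions: BH3·SMe2, THF, 0 °C → rt; aqueous work-up
Reagents that add atoms: none
Why: Borane reduces a free carboxylic acid much faster than a lactone (chemoselective acid reduction), and the base-free conditions avoid translactonisation of the hydroxymethyl lactone.

Step 17
Reactants: 24 hydroxymethyl lactone; 16 benzylic trichloroacetimidate
Product: 25 (4R,5S)-5-(4-benzyloxy-3-methoxyphenyl)-4-{[(ring B)methoxy]methyl}dihydrofuran-2(3H)-one, the benzylic ether of 24 with the bis-TBS bis(dihydrobenzofuran)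
Conditions: TMSOTf (5 mol%), 4 Å molecular sieves, CH2Cl2, −78 → −40 °C; Et3N quench
Reagents that add atoms: none
Why: Acid-catalysed O-alkylation with a benzylic trichloroacetimidate should let the primary alcohol capture the electron-rich ring B benzylic electrophile at low temperature, which avoids the base-induced translactonisation of 24 and keeps the TBS ethers.

Step 18
Reactants: 25 lactone ether
Product: 27 (4R,5S)-3-diazo-5-(4-benzyloxy-3-methoxyphenyl)-4-{[(ring B)methoxy]methyl}dihydrofuran-2(3H)-one, via α-trifluoroacetyl lactone 26 (not isolated)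
Conditions: LiN(SiMe3)2, THF, −78 °C; CF3CO2CH2CF3; 5% HCl work-up; then 4-acetamidobenzenesulfonyl azide, Et3N, H2O (1 equiv), MeCN, rt
Reagents that add atoms: 2,2,2-trifluoroethyl trifluoroacetate, O=C(OCC(F)(F)F)C(F)(F)F; 4-acetamidobenzenesulfonyl azide, CC(=O)Nc1ccc(cc1)S(=O)(=O)N=[N+]=[N-]
Why: In this deacylative (detrifluoroacetylative) Regitz-type diazo transfer the lactone lithium enolate is C-trifluoroacetylated and the activated α-position then takes the diazo group from the sulfonyl azide with loss of the trifluoroacetyl group, without involving the two lactone stereocentres.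

Step 19
Reactants: 27 α-diazo lactone
Product: 28 (1S,4S,5R,8R)-4-(4-benzyloxy-3-methoxyphenyl)-8-(ring B aryl)-3,7-dioxabicyclo[3.3.0]octan-2-one (cis-fused; ring A exo at C4, ring B endo at C8)
Conditions: Rh2(OAc)4 (2 mol%), CH2Cl2, rt, slow addition of 27
Reagents that add atoms: none
Why: Rh2(OAc)4 (divalent rhodium) takes N2 from 27 and gives an electrophilic rhodium carbenoid at the lactone α-carbon (the future C3), which inserts into a benzylic ether C–H bond five atoms away through a three-centre, hydride-transfer-like transition state and so forms the C2–C3 bond in one concerted event. The closest known reaction type is the dirhodium tetracarboxylate-catalysed 1,5 C–H insertion of α-diazo-γ-butyrolactones into ether C–H bonds, which gives furofuranones with an endo aryl group. The tetrahydrofuran closes by this 1,5 insertion through a five-membered cyclic transition state, and because the tether hangs from the future C4 the new ring can only be cis-fused to the lactone. C3 is therefore set by the C4 stereocentre made in the aldol step, and C2 is set kinetically: of the two diastereotopic benzylic hydrogens, the one transferred is that whose transition state turns ring B away from the dirhodium core on the convex face, which leaves ring B endo (cis to the lactone carbonyl carbon). The step needs site selectivity and chemoselectivity: this CH2 is the only C–H within 1,5 reach, it is activated by the ether oxygen and by electron-rich ring B, and slow addition at high dilution holds back carbene dimerisation and the 1,2-hydride shift to the butenolide. The ring A carbon of the lactone stays exo and unchanged.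

Step 20
Reactants: 28 endo-aryl furofuranone
Product: 29 (2R,3S,4R)-4-(4-hydroxy-3-methoxybenzyl)-2-(ring B aryl)tetrahydrofuran-3-carboxylic acid (all-cis; both TBS ethers kept, ring A and ring D phenols free)
Conditions: H2 (1 atm), Pd/C (10% palladium on carbon), EtOAc, rt, stopped when the lactone is consumed
Reagents that add atoms: none
Why: Catalytic hydrogenolysis should cleave the two aryl benzyl ethers and the benzylic lactone C–O bond (a benzylic carboxylate on an electron-rich ring) before the cyclic benzylic ether bonds of the tetrahydrofuran and dihydrobenzofurans, so the former lactone carbinol becomes the ring A CH2 on C4 and the carbonyl carbon becomes CO2H on C3 with no other stereocentre touched.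

Step 21
Reactants: 29 all-cis tetrahydrofuran acid
Product: 30 bis-TBS ether of the target (C3 CH2OH free, both phenols free)
Conditions: BH3·THF (excess), THF, 0 °C → rt; MeOH then aqueous work-up
Reagents that add atoms: none
Why: Borane reduction takes the carboxylic acid chemoselectively to CH2OH (the phenols only form aryloxyboranes that hydrolyse on work-up) without base or strong acid, so C3 and the acid-labile benzylic ether carbon C2 keep the all-cis arrangement.

Step 22
Reactants: 30 bis-TBS ether of the target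
Product: 31 target CNP0395728.1, (2R,3R,4R)-tetrahydrofuran with unit B (2R,3S) and unit C (2S,3R)
Conditions: Bu4NF, AcOH, THF, 0 °C → rt
Reagents that add atoms: none
Why: Fluoride-mediated desilylation buffered with acetic acid should remove both TBS ethers under conditions too mild to epimerise C2 or open the dihydrobenzofurans.

**Compound list**

1 | 5-iodovanillin | COc1cc(C=O)cc(I)c1O | starting material
2 | 4-benzyloxy-3-methoxybenzyl alcohol | COc1cc(CO)ccc1OCc1ccccc1 | starting material
3 | 4-[(4-benzyloxy-3-methoxybenzyl)oxy]-3-iodo-5-methoxybenzaldehyde | COc1cc(C=O)cc(I)c1OCc1ccc(OCc2ccccc2)c(OC)c1 | intermediate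
4 | ethyl 2-{2-[(4-benzyloxy-3-methoxybenzyl)oxy]-5-formyl-3-methoxyphenyl}-2-diazoacetate | CCOC(=O)C(=[N+]=[N-])c1cc(C=O)cc(OC)c1OCc1ccc(OCc2ccccc2)c(OC)c1 | intermediate
5 | ethyl (2S,3R)-2-(4-benzyloxy-3-methoxyphenyl)-5-formyl-7-methoxy-2,3-dihydrobenzofuran-3-carboxylate (cis, not isolated) | O=Cc1cc(OC)c2c(c1)[C@@H](C(=O)OCC)[C@@H](c1ccc(OCc3ccccc3)c(OC)c1)O2 | intermediate
6 | ethyl (2S,3S)-2-(4-benzyloxy-3-methoxyphenyl)-5-formyl-7-methoxy-2,3-dihydrobenzofuran-3-carboxylate (trans) | O=Cc1cc(OC)c2c(c1)[C@H](C(=O)OCC)[C@@H](c1ccc(OCc3ccccc3)c(OC)c1)O2 | intermediate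
7 | ethyl (2S,3S)-2-(4-benzyloxy-3-methoxyphenyl)-5-(hydroxymethyl)-7-methoxy-2,3-dihydrobenzofuran-3-carboxylate | OCc1cc(OC)c2c(c1)[C@H](C(=O)OCC)[C@@H](c1ccc(OCc3ccccc3)c(OC)c1)O2 | intermediate
8 | ethyl (2S,3S)-2-(4-benzyloxy-3-methoxyphenyl)-5-[(4-formyl-2-iodo-6-methoxyphenoxy)methyl]-7-methoxy-2,3-dihydrobenzofuran-3-carboxylate | COc1cc(C=O)cc(I)c1OCc1cc(OC)c2c(c1)[C@H](C(=O)OCC)[C@@H](c1ccc(OCc3ccccc3)c(OC)c1)O2 | intermediate
9 | ethyl (2S,3S)-2-(4-benzyloxy-3-methoxyphenyl)-5-{[2-(1-diazo-2-ethoxy-2-oxoethyl)-4-formyl-6-methoxyphenoxy]methyl}-7-methoxy-2,3-dihydrobenzofuran-3-carboxylate | CCOC(=O)C(=[N+]=[N-])c1cc(C=O)cc(OC)c1OCc1cc(OC)c2c(c1)[C@H](C(=O)OCC)[C@@H](c1ccc(OCc3ccccc3)c(OC)c1)O2 | intermediate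
10 | diester aldehyde with unit B cis (2R,3S) and unit C trans (2S,3S) (not isolated) | O=Cc1cc(OC)c2c(c1)[C@H](C(=O)OCC)[C@H](c1cc(OC)c3c(c1)[C@H](C(=O)OCC)[C@@H](c1ccc(OCc4ccccc4)c(OC)c1)O3)O2 | intermediate
11 | ethyl (2R,3R)-2-[(2S,3S)-2-(4-benzyloxy-3-methoxyphenyl)-3-(ethoxycarbonyl)-7-methoxy-2,3-dihydrobenzofuran-5-yl]-5-formyl-7-methoxy-2,3-dihydrobenzofuran-3-carboxylate | O=Cc1cc(OC)c2c(c1)[C@@H](C(=O)OCC)[C@H](c1cc(OC)c3c(c1)[C@H](C(=O)OCC)[C@@H](c1ccc(OCc4ccccc4)c(OC)c1)O3)O2 | intermediate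
12 | bis(dihydrobenzofuran) triol, unit B (2R,3S), unit C (2S,3R) | OCc1cc(OC)c2c(c1)[C@@H](CO)[C@H](c1cc(OC)c3c(c1)[C@H](CO)[C@@H](c1ccc(OCc4ccccc4)c(OC)c1)O3)O2 | intermediate
13 | ring B aldehyde diol | O=Cc1cc(OC)c2c(c1)[C@@H](CO)[C@H](c1cc(OC)c3c(c1)[C@H](CO)[C@@H](c1ccc(OCc4ccccc4)c(OC)c1)O3)O2 | intermediate
14 | ring B aldehyde bis-TBS ether | O=Cc1cc(OC)c2c(c1)[C@@H](CO[Si](C)(C)C(C)(C)C)[C@H](c1cc(OC)c3c(c1)[C@H](CO[Si](C)(C)C(C)(C)C)[C@@H](c1ccc(OCc4ccccc4)c(OC)c1)O3)O2 | intermediate
15 | ring B benzylic alcohol bis-TBS ether | OCc1cc(OC)c2c(c1)[C@@H](CO[Si](C)(C)C(C)(C)C)[C@H](c1cc(OC)c3c(c1)[C@H](CO[Si](C)(C)C(C)(C)C)[C@@H](c1ccc(OCc4ccccc4)c(OC)c1)O3)O2 | intermediate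
16 | ring B benzylic trichloroacetimidate | N=C(OCc1cc(OC)c2c(c1)[C@@H](CO[Si](C)(C)C(C)(C)C)[C@H](c1cc(OC)c3c(c1)[C@H](CO[Si](C)(C)C(C)(C)C)[C@@H](c1ccc(OCc4ccccc4)c(OC)c1)O3)O2)C(Cl)(Cl)Cl | intermediate
17 | (S)-4-benzyloxazolidin-2-one | O=C1N[C@@H](Cc2ccccc2)CO1 | starting material
18 | methyl 4-chloro-4-oxobutanoate | COC(=O)CCC(=O)Cl | starting material
19 | methyl 4-[(S)-4-benzyl-2-oxooxazolidin-3-yl]-4-oxobutanoate | COC(=O)CCC(=O)N1[C@@H](Cc2ccccc2)COC1=O | intermediate
20 | 4-benzyloxy-3-methoxybenzaldehyde | COc1cc(C=O)ccc1OCc1ccccc1 | starting material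
21 | methyl (3S,4S)-3-[(S)-4-benzyl-2-oxooxazolidine-3-carbonyl]-4-(4-benzyloxy-3-methoxyphenyl)-4-hydroxybutanoate (not isolated) | O[C@H](c1ccc(OCc2ccccc2)c(OC)c1)[C@@H](C(=O)N1[C@@H](Cc2ccccc2)COC1=O)CC(=O)OC | intermediate
22 | (S)-4-benzyl-3-{[(2S,3S)-2-(4-benzyloxy-3-methoxyphenyl)-5-oxotetrahydrofuran-3-yl]carbonyl}oxazolidin-2-one | O=C1O[C@H](c2ccc(OCc3ccccc3)c(OC)c2)[C@@H](C(=O)N2[C@@H](Cc3ccccc3)COC2=O)C1 | intermediate
23 | (2S,3S)-2-(4-benzyloxy-3-methoxyphenyl)-5-oxotetrahydrofuran-3-carboxylic acid | O=C1O[C@H](c2ccc(OCc3ccccc3)c(OC)c2)[C@@H](C(=O)O)C1 | intermediate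
24 | (4R,5S)-5-(4-benzyloxy-3-methoxyphenyl)-4-(hydroxymethyl)dihydrofuran-2(3H)-one | O=C1O[C@H](c2ccc(OCc3ccccc3)c(OC)c2)[C@@H](CO)C1 | intermediate
25 | (4R,5S) lactone benzylic ether with the bis-TBS bis(dihydrobenzofuran) | O=C1O[C@H](c2ccc(OCc3ccccc3)c(OC)c2)[C@@H](COCc2cc(OC)c3c(c2)[C@@H](CO[Si](C)(C)C(C)(C)C)[C@H](c2cc(OC)c4c(c2)[C@H](CO[Si](C)(C)C(C)(C)C)[C@@H](c2ccc(OCc5ccccc5)c(OC)c2)O4)O3)C1 | intermediate
26 | α-trifluoroacetyl derivative of 25 (α-carbon unassigned, keto/enol; not isolated) | O=C1O[C@H](c2ccc(OCc3ccccc3)c(OC)c2)[C@@H](COCc2cc(OC)c3c(c2)[C@@H](CO[Si](C)(C)C(C)(C)C)[C@H](c2cc(OC)c4c(c2)[C@H](CO[Si](C)(C)C(C)(C)C)[C@@H](c2ccc(OCc5ccccc5)c(OC)c2)O4)O3)C1C(=O)C(F)(F)F | intermediate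
27 | (4R,5S)-3-diazo lactone ether | O=C1O[C@H](c2ccc(OCc3ccccc3)c(OC)c2)[C@@H](COCc2cc(OC)c3c(c2)[C@@H](CO[Si](C)(C)C(C)(C)C)[C@H](c2cc(OC)c4c(c2)[C@H](CO[Si](C)(C)C(C)(C)C)[C@@H](c2ccc(OCc5ccccc5)c(OC)c2)O4)O3)C1=[N+]=[N-] | intermediate
28 | (1S,4S,5R,8R) endo-aryl furofuranone | O=C1O[C@H](c2ccc(OCc3ccccc3)c(OC)c2)[C@H]2CO[C@@H](c3cc(OC)c4c(c3)[C@@H](CO[Si](C)(C)C(C)(C)C)[C@H](c3cc(OC)c5c(c3)[C@H](CO[Si](C)(C)C(C)(C)C)[C@@H](c3ccc(OCc6ccccc6)c(OC)c3)O5)O4)[C@H]21 | intermediate
29 | (2R,3S,4R) all-cis tetrahydrofuran-3-carboxylic acid, bis-TBS, phenols free | COc1cc(C[C@H]2CO[C@@H](c3cc(OC)c4c(c3)[C@@H](CO[Si](C)(C)C(C)(C)C)[C@H](c3cc(OC)c5c(c3)[C@H](CO[Si](C)(C)C(C)(C)C)[C@@H](c3ccc(O)c(OC)c3)O5)O4)[C@H]2C(=O)O)ccc1O | intermediate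
30 | bis-TBS ether of the target | COc1cc(C[C@H]2CO[C@@H](c3cc(OC)c4c(c3)[C@@H](CO[Si](C)(C)C(C)(C)C)[C@H](c3cc(OC)c5c(c3)[C@H](CO[Si](C)(C)C(C)(C)C)[C@@H](c3ccc(O)c(OC)c3)O5)O4)[C@H]2CO)ccc1O | intermediate
31 | CNP0395728.1 | COc1cc(C[C@H]2CO[C@@H](c3cc(OC)c4c(c3)[C@@H](CO)[C@H](c3cc(OC)c5c(c3)[C@H](CO)[C@@H](c3ccc(O)c(OC)c3)O5)O4)[C@H]2CO)ccc1O | target

**Step count**

Total: 22 steps. Longest linear sequence: 18 steps (steps 1–12, then 17–22); the lactone branch (steps 13–16) joins at step 17.

**Steps most likely to fail**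

1. Step 19. The carbenoid may be lost to 1,2-hydride migration from the neighbouring C–H (butenolide formation) or to dimerisation, or the insertion may show poor endo/exo control on this large substrate. The fallback sets out from 24 and 14 and returns at 28. Alcohol 24 is silylated (Et3SiCl, imidazole, CH2Cl2) to the triethylsilyl ether F1. Its lithium enolate (LiN(SiMe3)2, THF, −78 °C) is added to aldehyde 14 to give the aldol adduct F2, whose two new centres need no control because both are reset later. Dess–Martin oxidation gives the β-keto lactone F3. Et3SiH with catalytic TMSOTf (CH2Cl2/MeCN, −78 → −40 °C) then effects an intramolecular reductive etherification: the silyl ether oxygen adds to the aryl ketone, the aryl-stabilised bicyclic oxocarbenium ion can only be cis-fused (the α-carbon is epimerisable), and hydride should enter from the convex face, leaving ring B endo and giving 28.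

2. Step 20. Hydrogenolysis may run on into the tetrahydrofuran C2–O1 bond or a dihydrobenzofuran C–O bond before the lactone C–O bond is fully cleaved, or stall at the debenzylated lactone. The fallback sets out from 28 and returns at 31. LiAlH4 (THF, 0 °C) opens the lactone to the diol F4. The primary alcohol is silylated selectively (TBSCl, imidazole, CH2Cl2, 0 °C) to the secondary benzylic alcohol F5. NaH, CS2 and MeI give the xanthate F6. Bu3SnH and AIBN (toluene, 90 °C; Barton–McCombie deoxygenation through the ring A benzylic radical) give the deoxygenated tris-silyl ether F7. Bu4NF/AcOH gives the bis(benzyl ether) F8, and a short hydrogenolysis (H2, Pd/C, EtOAc) that now has only two aryl benzyl ethers to cleave gives 31.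

3. Step 17. The electron-rich imidate may rearrange to the N-benzyl trichloroacetamide or alkylate one of the electron-rich arenes faster than it etherifies the alcohol, or silyl groups may be lost to the acid. The fallback sets out from 24 and 14 and returns at 25. Alcohol 24 is converted (Me3SiCl, Et3N, CH2Cl2) into the trimethylsilyl ether F9. F9 is combined with aldehyde 14, Et3SiH and catalytic TMSOTf (CH2Cl2, −78 °C) in a reductive etherification that should give 25 directly; steps 11 and 12 are then not needed.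

**Further compounds**

F1 | step 19 | triethylsilyl ether of 24 | O=C1O[C@H](c2ccc(OCc3ccccc3)c(OC)c2)[C@@H](CO[Si](CC)(CC)CC)C1
F2 | step 19 | aldol adduct of F1 with 14 (α-carbon and carbinol unassigned) | O=C1O[C@H](c2ccc(OCc3ccccc3)c(OC)c2)[C@@H](CO[Si](CC)(CC)CC)C1C(O)c1cc(OC)c2c(c1)[C@@H](CO[Si](C)(C)C(C)(C)C)[C@H](c1cc(OC)c3c(c1)[C@H](CO[Si](C)(C)C(C)(C)C)[C@@H](c1ccc(OCc4ccccc4)c(OC)c1)O3)O2
F3 | step 19 | β-keto lactone (α-carbon unassigned) | O=C1O[C@H](c2ccc(OCc3ccccc3)c(OC)c2)[C@@H](CO[Si](CC)(CC)CC)C1C(=O)c1cc(OC)c2c(c1)[C@@H](CO[Si](C)(C)C(C)(C)C)[C@H](c1cc(OC)c3c(c1)[C@H](CO[Si](C)(C)C(C)(C)C)[C@@H](c1ccc(OCc4ccccc4)c(OC)c1)O3)O2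
F4 | step 20 | diol from reduction of 28 | O[C@H](c1ccc(OCc2ccccc2)c(OC)c1)[C@H]1CO[C@@H](c2cc(OC)c3c(c2)[C@@H](CO[Si](C)(C)C(C)(C)C)[C@H](c2cc(OC)c4c(c2)[C@H](CO[Si](C)(C)C(C)(C)C)[C@@H](c2ccc(OCc5ccccc5)c(OC)c2)O4)O3)[C@H]1CO
F5 | step 20 | primary TBS ether of F4 (secondary benzylic alcohol free) | O[C@H](c1ccc(OCc2ccccc2)c(OC)c1)[C@H]1CO[C@@H](c2cc(OC)c3c(c2)[C@@H](CO[Si](C)(C)C(C)(C)C)[C@H](c2cc(OC)c4c(c2)[C@H](CO[Si](C)(C)C(C)(C)C)[C@@H](c2ccc(OCc5ccccc5)c(OC)c2)O4)O3)[C@H]1CO[Si](C)(C)C(C)(C)C
F6 | step 20 | S-methyl xanthate of F5 | CSC(=S)O[C@H](c1ccc(OCc2ccccc2)c(OC)c1)[C@H]1CO[C@@H](c2cc(OC)c3c(c2)[C@@H](CO[Si](C)(C)C(C)(C)C)[C@H](c2cc(OC)c4c(c2)[C@H](CO[Si](C)(C)C(C)(C)C)[C@@H](c2ccc(OCc5ccccc5)c(OC)c2)O4)O3)[C@H]1CO[Si](C)(C)C(C)(C)C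
F7 | step 20 | deoxygenated tris-TBS bis(benzyl ether) of the target | COc1cc(C[C@H]2CO[C@@H](c3cc(OC)c4c(c3)[C@@H](CO[Si](C)(C)C(C)(C)C)[C@H](c3cc(OC)c5c(c3)[C@H](CO[Si](C)(C)C(C)(C)C)[C@@H](c3ccc(OCc6ccccc6)c(OC)c3)O5)O4)[C@H]2CO[Si](C)(C)C(C)(C)C)ccc1OCc1ccccc1
F8 | step 20 | bis(benzyl ether) of the target | COc1cc(C[C@H]2CO[C@@H](c3cc(OC)c4c(c3)[C@@H](CO)[C@H](c3cc(OC)c5c(c3)[C@H](CO)[C@@H](c3ccc(OCc6ccccc6)c(OC)c3)O5)O4)[C@H]2CO)ccc1OCc1ccccc1
F9 | step 17 | trimethylsilyl ether of 24 | O=C1O[C@H](c2ccc(OCc3ccccc3)c(OC)c2)[C@@H](CO[Si](C)(C)C)C1
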